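## The problem

The target is a flavonol: a 4H-chromen-4-one (rings A and C) with an aryl ring B on C2 and seven oxygen substituents on the periphery. Four of them are free hydroxyls (C3, C5, C2', C4') and three are methyl ethers (C7, C8, C5'). The task is therefore one of placing and differentiating oxygen on a 5,7,8-trioxygenated ring A and a 2',4',5'-trioxygenated ring B. There is no stereocentre, so every selectivity question is one of regiochemistry: which ring A carbon takes O1 and which the carbonyl, C8 against C6, and one phenol against another. The free compound is an electron-rich polyphenol. Its 3-hydroxy-4-pyranone and its 5,8-dioxygenated ring A oxidise readily in base and air, and the pyranone opens when hydroxide or alkoxide adds at C2, so the phenols should be unmasked last and under neutral conditions. The feature that invites a short construction is that C8a carries O1 while its neighbour C4a carries the C4 carbonyl. These two ortho substituents can be added together across a C4a≡C8a aryne, and the C5 oxygen beside C4a tells the aryne which end takes oxygen. The price is that C3 arrives as CH and C8 must stay unsubstituted in the aryne, so both oxygens have to be introduced afterwards.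

## Retrosynthesis

**Target 28 to 27.** The three O–benzyl bonds at O3, O2' and O4' are cut last. Benzyl ethers survive base, acid, organolithium reagents, fluoride and persulfate, and they fall together under neutral hydrogenolysis, which the sensitive polyphenol tolerates. Methyl ethers cannot serve here, because the three methoxyls of the target must remain.

**27 to 24 through 26.** The C8–O bond and the 8-O-methyl bond are cut. In 24 the only free phenol is the C5 hydroxyl, and C8 is para to it, so an Elbs persulfate oxidation delivers oxygen there. In hydroquinone 26 the C5 hydroxyl is locked in a hydrogen bond to the C4 carbonyl, so one equivalent of methylating agent should take the C8 hydroxyl alone. Carrying the C8 oxygen from the start would be shorter, but it would put a second alkoxy group beside the aryne and cancel the regiocontrol of the key step.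

**24 to 19 through 23 and 22.** The C3–O bond is cut. Flavone 19 has a single acidic vinylic hydrogen at C3, which lithiation, borylation and peroxide oxidation convert to the flavonol 22. The enolic hydroxyl is capped as a benzyl ether (23) so that it does not interfere with the persulfate step. The C5 acetal is then removed by mild acid to expose the one phenol that directs the oxidation (24).

**19 to 9 and 16 (key disconnection).** O1–C8a, C4–C4a and O1–C2 are cut together. This removes ring C and divides the molecule into a ring A aryne precursor 9 and a ring B arylpropiolic acid 16 of similar size. A chalcone or diketone route would need a fully substituted 2-hydroxyacetophenone and a separate oxidation-state adjustment. Here the acid brings C2, C3 and C4 at the correct oxidation level. The forward reaction must add the carboxylate oxygen only at the aryne carbon remote from the C5 oxygen and must close ring C in the 6-endo mode.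

**9 to 1 through 7, 3 and 2.** The C–Si and O–S bonds of the silyl triflate are cut. Mono-protection of the symmetric diol 1 gives 2. The remaining phenol becomes an N-isopropylcarbamate (3), which directs lithiation to the position it shares with the methoxymethoxy group; silylation gives 7. The carbamate is then removed by base and replaced by triflate. The more obvious sequence, silylation between two acetals and acidic removal of one of them, is avoided. That arylsilane carries three oxygen donors ortho and para to silicon and would be protodesilylated by the acid needed to cleave the acetal.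

**16 to 14 and 15, and 14 to 10 through 13 and 12.** The aryl–alkyne bond is cut to iodide 14 and propiolic acid 15, which a copper-free Sonogashira coupling joins in one step without a separate carboxylation. Iodide 14 comes from iodination of 13 at its most activated and least hindered position. Compound 13 comes from 3-(benzyloxy)-4-methoxybenzaldehyde 10 by Baeyer–Villiger oxidation to phenol 12 and benzylation. The aldehyde carbon of 10 is exchanged for the C2' oxygen, and the methoxyl of 10 becomes the C5' methoxyl.

## Roads not taken

**Alternative 1:** The cut is the C2–C1' bond, with O3 and O2' joined beforehand by a methylene acetal. In the forward direction the bromoaryl acetal A2 is treated with Pd(OAc)2, PCy3·HBF4, K2CO3 and pivalic acid. Zerovalent palladium inserts into C1'–Br, the divalent arylpalladium metalates C2–H of the chromone, and reductive elimination gives the dioxepine-bridged flavonol A1.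
- Merits: ring A arrives fully oxygenated and the C3 oxygen is present from the outset, so neither a late C3 oxidation nor a persulfate step is needed. The tether fixes the site of arylation and protects two hydroxyls at once.
- Weak points: the mixed formaldehyde acetal between an enolic hydroxyl and a phenol has to be made through a labile aryl chloromethyl ether. The C–H metalation must close a seven-membered ring through an eight-membered palladacycle, where loss of bromine by reduction competes. The chromone half needs a multistep synthesis of its own. At the end the bridge and the chelated C5 methyl ether must both be cleaved without touching the three methoxyls that stay.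
- Comparison: in late-stage economy this road is better than the chosen plan. Against that the chosen plan sets a key step of a known reaction type, two simple fragments and a final deprotection that is a neutral hydrogenolysis.

**Alternative 2:** The cut is C4a–C5; ring C comes from kojic acid A5 and ring A is grown onto it. In the forward direction, heating the tert-butyl β-keto ester A4 expels the tert-butoxy group as its alcohol and gives an acylketene. The dienol form of this ketene closes by 6π electrocyclization onto the pyranone C4a=C8a bond, and tautomerization gives A3.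
- Merits: the C3 oxygen is inherited from A5 and ring A emerges with its C8 methoxyl and both hydroxyls. Only a 7-O-methylation (easy, since the C5 hydroxyl is chelated) and hydrogenolysis remain, which is a shorter finish than that of the chosen plan and has no low-yielding oxidation.
- Weak points: A4 is laborious to assemble, needing arylation of the pyranone carbon next to the ring oxygen and a four-carbon homologation of the hydroxymethyl group with an α-methoxy ketone. The electrocyclization has to engage a double bond that belongs to a cross-conjugated, partly aromatic 4-pyranone. Acylketenes also dimerize or are trapped at oxygen when cyclization is slow.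
- Comparison: the end game is clearly superior. The chosen plan answers with a ring-forming step that has direct precedent on the flavone skeleton and with precursors reached in four steps each.

**Alternative 3:** The cut takes ring B apart at C5'–C6', C1'–C2' and C2'–C3'. In the forward direction the alkenyl(methoxy)carbene complex A8 of zerovalent chromium, the 2-ethynylchromone A7 and one carbonyl ligand combine in a Dötz benzannulation to give A6 with a free C2' phenol.
- Merits: ring A and the C3 oxygen are complete before the key step. The three ring B oxygens are formed already differentiated (free hydroxyl, acetal, methyl ether), and the regiochemistry with terminal alkynes is dependable.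
- Weak points: the reaction is stoichiometric in chromium. A8 carries an acid-labile enol acetal. A7 is an electron-poor alkyne conjugated to the chromone, a class that gives poor benzannulation yields, and it needs several steps to make. The product is a para-methoxyphenol that can be oxidised to a quinone during decomplexation. The C5 methyl ether must finally be cleaved selectively among four.
- Comparison: this road differentiates ring B better than the chosen plan and avoids late ring A oxidation. The chosen plan avoids stoichiometric heavy metal, uses a more robust alkyne partner and ends with a cleaner deprotection.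

Key step: step 9

Remark: the target has no stereocentre, so no SMILES below needs stereodescriptors; 3-(benzyloxy)-4-methoxybenzaldehyde (the benzyl ether of isovanillin) is taken as a commercial starting material.

## Route

Step 1
Reactants: 1 5-methoxyresorcinol (5-methoxybenzene-1,3-diol)
Product: 2 3-methoxy-5-(methoxymethoxy)phenol
Conditions: MOMCl (1.0 equiv), K2CO3, acetone, 0 °C to rt
Reagents that add atoms: chloromethyl methyl ether, COCCl
Why: Williamson-type O-alkylation of a symmetric diol; one equivalent of the chloride limits bis-protection, and the mono-ether is easily separated from recovered diol (recycled) and bis-ether.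

Step 2
Reactants: 2 3-methoxy-5-(methoxymethoxy)phenol
Product: 3 3-methoxy-5-(methoxymethoxy)phenyl N-isopropylcarbamate
Conditions: iPrNCO, Et3N (cat.), CH2Cl2, rt
Reagents that add atoms: isopropyl isocyanate, CC(C)N=C=O
Why: Base-catalysed addition of a phenol to an isocyanate; it installs the strongest ortho-directing group on the oxygen that later becomes the triflate.

Step 3
Reactants: 3 3-methoxy-5-(methoxymethoxy)phenyl N-isopropylcarbamate
Product: 7 5-methoxy-3-(methoxymethoxy)-2-(trimethylsilyl)phenyl N-isopropylcarbamate, via N-silyl carbamate 4 (not isolated), via aryllithium 5 (not isolated), via N-silyl arylsilane 6 (not isolated)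
Conditions: Me3SiOTf, TMEDA, Et2O, 0 °C to rt; n-BuLi, TMEDA, −78 °C; Me3SiCl, −78 °C to rt; MeOH, aq. NH4Cl
Reagents that add atoms: chlorotrimethylsilane, C[Si](C)(C)Cl; trimethylsilyl trifluoromethanesulfonate, C[Si](C)(C)OS(=O)(=O)C(F)(F)F (its silyl group stays only in 4 to 6)
Why: Directed ortho-metalation: transient N-silylation blocks N-deprotonation and isocyanate loss, and n-BuLi/TMEDA should remove the hydrogen flanked by the carbamate and the chelating methoxymethoxy group in preference to the one flanked by carbamate and methoxyl. The near-neutral work-up hydrolyses only the N–Si bond and spares the acid-sensitive electron-rich arylsilane.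

Step 4
Reactants: 7 5-methoxy-3-(methoxymethoxy)-2-(trimethylsilyl)phenyl N-isopropylcarbamate
Product: 9 5-methoxy-3-(methoxymethoxy)-2-(trimethylsilyl)phenyl trifluoromethanesulfonate, via silylphenol 8 (not isolated)
Conditions: DBU, Et2NH, MeCN, 40 °C; then PhNTf2, rt
Reagents that add atoms: N-phenylbis(trifluoromethanesulfonimide), O=S(=O)(N(c1ccccc1)S(=O)(=O)C(F)(F)F)C(F)(F)F
Why: E1cB cleavage of the N-monoalkyl carbamate (DBU removes N–H, the isocyanate is trapped by Et2NH as a urea) frees the phenoxide, which is triflated in the same flask. No acid or fluoride touches the arylsilane or the acetal.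

Step 5
Reactants: 10 3-(benzyloxy)-4-methoxybenzaldehyde
Product: 12 3-(benzyloxy)-4-methoxyphenol, via aryl formate 11 (not isolated)
Conditions: mCPBA, CH2Cl2, rt; aq. NaHCO3 wash; then K2CO3 (cat.), MeOH, rt
Reagents that add atoms: 3-chloroperbenzoic acid, OOC(=O)c1cccc(Cl)c1
Why: Baeyer–Villiger oxidation of an electron-rich benzaldehyde, in which the para-methoxyl favours aryl migration; methanolysis of the formate gives the phenol.

Step 6
Reactants: 12 3-(benzyloxy)-4-methoxyphenol
Product: 13 2,4-bis(benzyloxy)-1-methoxybenzene
Conditions: BnBr, K2CO3, DMF, rt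
Reagents that add atoms: benzyl bromide, BrCc1ccccc1
Why: Williamson etherification of a phenol.

Step 7
Reactants: 13 2,4-bis(benzyloxy)-1-methoxybenzene
Product: 14 1,5-bis(benzyloxy)-2-iodo-4-methoxybenzene
Conditions: NIS, CF3CO2H (cat.), MeCN, 0 °C to rt
Reagents that add atoms: N-iodosuccinimide, O=C1CCC(=O)N1I
Why: Electrophilic aromatic iodination at the position para to one benzyloxy group and ortho to the other, the usual site for 1,2,4-trialkoxybenzenes; the position between the two benzyloxy groups is hindered and the one next to the methoxyl is activated by a single oxygen.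

Step 8
Reactants: 14 1,5-bis(benzyloxy)-2-iodo-4-methoxybenzene; 15 propiolic acid
Product: 16 3-[2,4-bis(benzyloxy)-5-methoxyphenyl]prop-2-ynoic acid
Conditions: Pd(PPh3)4 (5 mol %), DBU, DMSO, 35 °C; then aq. HCl
Reagents that add atoms: none
Why: Copper-free Sonogashira coupling of an aryl iodide with propiolic acid as its amidinium carboxylate; the absence of copper and the low temperature suppress decarboxylative coupling to the diarylalkyne.

Step 9
Reactants: 9 5-methoxy-3-(methoxymethoxy)-2-(trimethylsilyl)phenyl trifluoromethanesulfonate (1.5 equiv); 16 3-[2,4-bis(benzyloxy)-5-methoxyphenyl]prop-2-ynoic acid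
Product: 19 2-[2,4-bis(benzyloxy)-5-methoxyphenyl]-7-methoxy-5-(methoxymethoxy)-4H-chromen-4-one, via aryne 17 (not isolated), via hydroxyaryl ynone 18 (not isolated)
Conditions: CsF (4 equiv), THF, 125 °C, sealed tube
Reagents that add atoms: none
Why: CsF removes the silyl group of 9 and triflate leaves, giving aryne 17, while further fluoride turns 16 into its cesium carboxylate. The carboxylate oxygen adds to the aryne carbon remote from the methoxymethoxy group (future C8a), because this inductively withdrawing C5 oxygen and the distortion it causes place the developing negative charge on the carbon beside it (future C4a); the C7 methoxyl has only a weak opposing influence, as the behaviour of 3,5-dialkoxybenzynes shows. The aryl anion then attacks the neighbouring ester carbonyl through a four-membered transition state (a 1,3 acyl shift from oxygen to carbon), which forms C4–C4a and releases the phenoxide of ynone 18. This is the known fluoride-induced insertion of arynes into the C–O bond of carboxylic acids, which with arylpropiolic acids is known to continue to flavones. Ring C closes by 6-endo-dig oxa-Michael addition of the C8a phenoxide to the ynone β-carbon, forming O1–C2; an aprotic medium and a cesium phenoxide favour this mode over 5-exo-dig closure to an aurone. No stereocentre is formed. The high temperature is needed so that acyl transfer outruns protonation of the aryl anion, which would stop at the aryl ester. Benzyl ethers, the acetal and the methyl ethers are inert to fluoride and to the aryne.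

Step 10
Reactants: 19 2-[2,4-bis(benzyloxy)-5-methoxyphenyl]-7-methoxy-5-(methoxymethoxy)-4H-chromen-4-one
Product: 22 2-[2,4-bis(benzyloxy)-5-methoxyphenyl]-3-hydroxy-7-methoxy-5-(methoxymethoxy)-4H-chromen-4-one, via 3-lithioflavone 20 (not isolated), via flavon-3-yl boronate 21 (not isolated)
Conditions: LiN(iPr)2, THF, −78 °C; B(OMe)3, −78 to 0 °C; AcOH, 30% aq. H2O2, 0 °C to rt
Reagents that add atoms: hydrogen peroxide, OO; trimethyl borate, COB(OC)OC (its atoms stay only in 21)
Why: The C3 hydrogen of a flavone is the only one the amide base can remove (vinylic, alpha to the carbonyl, lithium held by the carbonyl oxygen); the borate traps the anion and peroxide converts C–B into C–O by 1,2-migration, the established lithiation–borylation–oxidation route from flavones to flavonols.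

Step 11
Reactants: 22 2-[2,4-bis(benzyloxy)-5-methoxyphenyl]-3-hydroxy-7-methoxy-5-(methoxymethoxy)-4H-chromen-4-one
Product: 23 3-(benzyloxy)-2-[2,4-bis(benzyloxy)-5-methoxyphenyl]-7-methoxy-5-(methoxymethoxy)-4H-chromen-4-one
Conditions: BnBr, K2CO3, DMF, rt
Reagents that add atoms: benzyl bromide, BrCc1ccccc1
Why: Williamson O-benzylation of the acidic enolic C3 hydroxyl, which masks the oxidation-prone flavonol unit before the persulfate step.

Step 12
Reactants: 23 3-(benzyloxy)-2-[2,4-bis(benzyloxy)-5-methoxyphenyl]-7-methoxy-5-(methoxymethoxy)-4H-chromen-4-one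
Product: 24 3-(benzyloxy)-2-[2,4-bis(benzyloxy)-5-methoxyphenyl]-5-hydroxy-7-methoxy-4H-chromen-4-one
Conditions: 3 M aq. HCl, MeOH/THF, 50 °C
Reagents that add atoms: none
Why: Acid-catalysed acetal cleavage; the C5 acetal is especially labile because the freed phenol is hydrogen-bonded to the C4 carbonyl, and benzyl and methyl ethers are untouched.

Step 13
Reactants: 24 3-(benzyloxy)-2-[2,4-bis(benzyloxy)-5-methoxyphenyl]-5-hydroxy-7-methoxy-4H-chromen-4-one
Product: 26 3-(benzyloxy)-2-[2,4-bis(benzyloxy)-5-methoxyphenyl]-5,8-dihydroxy-7-methoxy-4H-chromen-4-one, via aryl sulfate 25 (not isolated)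
Conditions: K2S2O8, aq. KOH, pyridine, 0 °C to rt; then 2 M aq. HCl, Na2SO3, 60 °C
Reagents that add atoms: potassium peroxodisulfate, [K+].[K+].[O-]S(=O)(=O)OOS(=O)(=O)[O-]
Why: Elbs persulfate oxidation: the phenolate of the only free phenol attacks the peroxide oxygen through its para carbon, C8, giving the aryl sulfate, which hot dilute acid hydrolyses. This is the classical entry from 5-hydroxyflavones to 5,8-dihydroxyflavones, and sulfite protects the hydroquinone from air.

Step 14
Reactants: 26 3-(benzyloxy)-2-[2,4-bis(benzyloxy)-5-methoxyphenyl]-5,8-dihydroxy-7-methoxy-4H-chromen-4-one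
Product: 27 3-(benzyloxy)-2-[2,4-bis(benzyloxy)-5-methoxyphenyl]-5-hydroxy-7,8-dimethoxy-4H-chromen-4-one
Conditions: Me2SO4 (1.05 equiv), K2CO3, acetone, reflux
Reagents that add atoms: dimethyl sulfate, COS(=O)(=O)OC
Why: Selective Williamson methylation: the C5 hydroxyl is held in a strong hydrogen bond to the C4 carbonyl and is far less nucleophilic than the free C8 hydroxyl, so one equivalent of reagent should methylate C8 only.

Step 15
Reactants: 27 3-(benzyloxy)-2-[2,4-bis(benzyloxy)-5-methoxyphenyl]-5-hydroxy-7,8-dimethoxy-4H-chromen-4-one
Product: 28 2-(2,4-dihydroxy-5-methoxyphenyl)-3,5-dihydroxy-7,8-dimethoxy-4H-chromen-4-one (CNP0319239.0)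
Conditions: H2 (1 atm), Pd/C (10%), THF/MeOH, rt
Reagents that add atoms: none
Why: Catalytic hydrogenolysis of the three benzyl ethers under neutral conditions; the tetrasubstituted, conjugated C2=C3 bond of a flavonol and the methyl ethers are not reduced.

## Compound list

1 | 5-methoxyresorcinol (5-methoxybenzene-1,3-diol) | COc1cc(O)cc(O)c1 | starting material
2 | 3-methoxy-5-(methoxymethoxy)phenol | COCOc1cc(O)cc(OC)c1 | intermediate
3 | 3-methoxy-5-(methoxymethoxy)phenyl N-isopropylcarbamate | COCOc1cc(OC)cc(OC(=O)NC(C)C)c1 | intermediate
4 | 3-methoxy-5-(methoxymethoxy)phenyl N-isopropyl-N-(trimethylsilyl)carbamate | COCOc1cc(OC)cc(OC(=O)N(C(C)C)[Si](C)(C)C)c1 | intermediate (not isolated)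
5 | [2-{[isopropyl(trimethylsilyl)carbamoyl]oxy}-4-methoxy-6-(methoxymethoxy)phenyl]lithium | COCOc1cc(OC)cc(OC(=O)N(C(C)C)[Si](C)(C)C)c1[Li] | intermediate (not isolated)
6 | 5-methoxy-3-(methoxymethoxy)-2-(trimethylsilyl)phenyl N-isopropyl-N-(trimethylsilyl)carbamate | COCOc1cc(OC)cc(OC(=O)N(C(C)C)[Si](C)(C)C)c1[Si](C)(C)C | intermediate (not isolated)
7 | 5-methoxy-3-(methoxymethoxy)-2-(trimethylsilyl)phenyl N-isopropylcarbamate | COCOc1cc(OC)cc(OC(=O)NC(C)C)c1[Si](C)(C)C | intermediate
8 | 5-methoxy-3-(methoxymethoxy)-2-(trimethylsilyl)phenol | COCOc1cc(OC)cc(O)c1[Si](C)(C)C | intermediate (not isolated)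
9 | 5-methoxy-3-(methoxymethoxy)-2-(trimethylsilyl)phenyl trifluoromethanesulfonate | COCOc1cc(OC)cc(OS(=O)(=O)C(F)(F)F)c1[Si](C)(C)C | intermediate
10 | 3-(benzyloxy)-4-methoxybenzaldehyde | COc1ccc(C=O)cc1OCc1ccccc1 | starting material
11 | 3-(benzyloxy)-4-methoxyphenyl formate | COc1ccc(OC=O)cc1OCc1ccccc1 | intermediate (not isolated)
12 | 3-(benzyloxy)-4-methoxyphenol | COc1ccc(O)cc1OCc1ccccc1 | intermediate
13 | 2,4-bis(benzyloxy)-1-methoxybenzene | COc1ccc(OCc2ccccc2)cc1OCc1ccccc1 | intermediate
14 | 1,5-bis(benzyloxy)-2-iodo-4-methoxybenzene | COc1cc(I)c(OCc2ccccc2)cc1OCc1ccccc1 | intermediate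
15 | propiolic acid (prop-2-ynoic acid) | C#CC(=O)O | starting material
16 | 3-[2,4-bis(benzyloxy)-5-methoxyphenyl]prop-2-ynoic acid | COc1cc(C#CC(=O)O)c(OCc2ccccc2)cc1OCc1ccccc1 | intermediate
17 | 5-methoxy-3-(methoxymethoxy)-1,2-didehydrobenzene (aryne) | COCOC1=CC(OC)=CC#C1 | intermediate (not isolated)
18 | 3-[2,4-bis(benzyloxy)-5-methoxyphenyl]-1-[2-hydroxy-4-methoxy-6-(methoxymethoxy)phenyl]prop-2-yn-1-one | COCOc1cc(OC)cc(O)c1C(=O)C#Cc1cc(OC)c(OCc2ccccc2)cc1OCc1ccccc1 | intermediate (not isolated)
19 | 2-[2,4-bis(benzyloxy)-5-methoxyphenyl]-7-methoxy-5-(methoxymethoxy)-4H-chromen-4-one | COCOc1cc(OC)cc2oc(-c3cc(OC)c(OCc4ccccc4)cc3OCc3ccccc3)cc(=O)c12 | intermediate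
20 | {2-[2,4-bis(benzyloxy)-5-methoxyphenyl]-7-methoxy-5-(methoxymethoxy)-4-oxo-4H-chromen-3-yl}lithium | COCOc1cc(OC)cc2oc(-c3cc(OC)c(OCc4ccccc4)cc3OCc3ccccc3)c([Li])c(=O)c12 | intermediate (not isolated)
21 | dimethyl {2-[2,4-bis(benzyloxy)-5-methoxyphenyl]-7-methoxy-5-(methoxymethoxy)-4-oxo-4H-chromen-3-yl}boronate | COCOc1cc(OC)cc2oc(-c3cc(OC)c(OCc4ccccc4)cc3OCc3ccccc3)c(B(OC)OC)c(=O)c12 | intermediate (not isolated)
22 | 2-[2,4-bis(benzyloxy)-5-methoxyphenyl]-3-hydroxy-7-methoxy-5-(methoxymethoxy)-4H-chromen-4-one | COCOc1cc(OC)cc2oc(-c3cc(OC)c(OCc4ccccc4)cc3OCc3ccccc3)c(O)c(=O)c12 | intermediate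
23 | 3-(benzyloxy)-2-[2,4-bis(benzyloxy)-5-methoxyphenyl]-7-methoxy-5-(methoxymethoxy)-4H-chromen-4-one | COCOc1cc(OC)cc2oc(-c3cc(OC)c(OCc4ccccc4)cc3OCc3ccccc3)c(OCc3ccccc3)c(=O)c12 | intermediate
24 | 3-(benzyloxy)-2-[2,4-bis(benzyloxy)-5-methoxyphenyl]-5-hydroxy-7-methoxy-4H-chromen-4-one | COc1cc(O)c2c(=O)c(OCc3ccccc3)c(-c3cc(OC)c(OCc4ccccc4)cc3OCc3ccccc3)oc2c1 | intermediate
25 | potassium 3-(benzyloxy)-2-[2,4-bis(benzyloxy)-5-methoxyphenyl]-5-hydroxy-7-methoxy-4-oxo-4H-chromen-8-yl sulfate | COc1cc(O)c2c(=O)c(OCc3ccccc3)c(-c3cc(OC)c(OCc4ccccc4)cc3OCc3ccccc3)oc2c1OS(=O)(=O)[O-].[K+] | intermediate (not isolated)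
26 | 3-(benzyloxy)-2-[2,4-bis(benzyloxy)-5-methoxyphenyl]-5,8-dihydroxy-7-methoxy-4H-chromen-4-one | COc1cc(O)c2c(=O)c(OCc3ccccc3)c(-c3cc(OC)c(OCc4ccccc4)cc3OCc3ccccc3)oc2c1O | intermediate
27 | 3-(benzyloxy)-2-[2,4-bis(benzyloxy)-5-methoxyphenyl]-5-hydroxy-7,8-dimethoxy-4H-chromen-4-one | COc1cc(O)c2c(=O)c(OCc3ccccc3)c(-c3cc(OC)c(OCc4ccccc4)cc3OCc3ccccc3)oc2c1OC | intermediate
28 | 2-(2,4-dihydroxy-5-methoxyphenyl)-3,5-dihydroxy-7,8-dimethoxy-4H-chromen-4-one (CNP0319239.0) | COc1cc(-c2oc3c(OC)c(OC)cc(O)c3c(=O)c2O)c(O)cc1O | target

## Step count and least certain steps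

Total step count: 15. Longest linear sequence: 11 steps (steps 1–4 and 9–15; the ring B branch, steps 5–8 and 9–15, has the same length).

**Step 9 (key step).** The most likely failures are three. The aryl anion may be protonated before acyl transfer, so that the reaction stops at the aryl ester. The electron-rich cesium arylpropiolate may lose CO2 at 125 °C. The ynone phenoxide may close in the 5-exo mode.

The fallback forms C4–C4a by acylation of an aryllithium and keeps the oxa-Michael closure. It sets out from 3 and 16 and returns at 19.
- Acid 16 is condensed with N,O-dimethylhydroxylamine hydrochloride (carbodiimide, CH2Cl2) to the Weinreb amide N-methoxy-N-methyl-3-[2,4-bis(benzyloxy)-5-methoxyphenyl]prop-2-ynamide F1.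
- Carbamate 3 is N-silylated and lithiated exactly as in step 3 (through 4 and 5). Aryllithium 5 is acylated with F1 at −78 °C and the N–Si bond is hydrolysed, giving 2-{3-[2,4-bis(benzyloxy)-5-methoxyphenyl]prop-2-ynoyl}-5-methoxy-3-(methoxymethoxy)phenyl N-isopropylcarbamate F2.
- DBU and Et2NH in MeCN then remove the carbamate, and the liberated phenoxide of 18 should close ring C to 19.

**Step 3.** Lithiation may take place partly at the other ortho position, between the carbamate and the methoxyl, which would lead to the isomeric aryne and finally to a 5-methoxy-7-(methoxymethoxy)flavone. Carbamoyl migration to carbon on warming and attack of the silyl triflate on the acetal are lesser risks.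

The fallback makes the lithiation site unambiguous by symmetry. It sets out from 1 and returns at 8.
- Diol 1 is treated with two equivalents of isopropyl isocyanate to give 5-methoxy-1,3-phenylene bis(N-isopropylcarbamate) F3.
- Double N-silylation, lithiation at the only position flanked by two carbamates and silylation give 5-methoxy-2-(trimethylsilyl)-1,3-phenylene bis(N-isopropylcarbamate) F4.
- DBU and Et2NH remove both carbamates to give 5-methoxy-2-(trimethylsilyl)benzene-1,3-diol F5.
- Mono-alkylation with MOMCl and K2CO3 gives phenol 8, which is triflated with PhNTf2 as in the second stage of step 4 to reach 9.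

**Step 13.** Elbs oxidations characteristically stop at partial conversion. In addition the lipophilic tribenzyl ether may dissolve poorly in the alkaline medium, the pyranone may open under hydroxide, and the hydroquinone may be over-oxidised to a quinone.

The fallback introduces the C8 oxygen by halogenation and copper-mediated etherification. It sets out from 23 and returns at 27.
- NIS in DMF should iodinate the 5,7-dialkoxy ring A at C8, giving 3-(benzyloxy)-2-[2,4-bis(benzyloxy)-5-methoxyphenyl]-8-iodo-7-methoxy-5-(methoxymethoxy)-4H-chromen-4-one F6.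
- CuBr and NaOMe in MeOH/DMF at 100 °C exchange iodine for methoxyl, giving 3-(benzyloxy)-2-[2,4-bis(benzyloxy)-5-methoxyphenyl]-7,8-dimethoxy-5-(methoxymethoxy)-4H-chromen-4-one F7.
- Aqueous HCl in MeOH/THF removes the acetal and gives 27.

**Step 10.** The amide base may add to C2 with opening of the pyranone instead of removing the C3 hydrogen, or the lithiated flavone may be trapped incompletely by the borate.

The fallback oxidises the enol ether double bond directly. It sets out from 19 and returns at 24, so that steps 11 and 12 are replaced.
- Dimethyldioxirane in acetone/CH2Cl2 at 0 °C gives the racemic, necessarily cis-fused epoxide 2-[2,4-bis(benzyloxy)-5-methoxyphenyl]-2,3-epoxy-7-methoxy-5-(methoxymethoxy)chroman-4-one F8.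
- TsOH·H2O in CH2Cl2/MeOH opens the epoxide to the flavonol and removes the acetal, giving 2-[2,4-bis(benzyloxy)-5-methoxyphenyl]-3,5-dihydroxy-7-methoxy-4H-chromen-4-one F9.
- One equivalent of BnBr with K2CO3 in acetone should benzylate the C3 hydroxyl in preference to the chelated C5 hydroxyl and give 24.

**Step 8.** The coupled acid may decarboxylate and couple a second time to a diarylalkyne, and the hindered, electron-rich iodide may undergo oxidative addition slowly.

The fallback separates coupling from carboxylation. It sets out from 14 and returns at 16.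
- Sonogashira coupling with ethynyltrimethylsilane (PdCl2(PPh3)2, CuI, Et3N) gives {[2,4-bis(benzyloxy)-5-methoxyphenyl]ethynyl}trimethylsilane F10.
- K2CO3 in MeOH gives 1,5-bis(benzyloxy)-2-ethynyl-4-methoxybenzene F11.
- Deprotonation with n-BuLi in THF at −78 °C and quenching with CO2 gives 16.

## Further compounds

F1 | step 9 | N-methoxy-N-methyl-3-[2,4-bis(benzyloxy)-5-methoxyphenyl]prop-2-ynamide | COc1cc(C#CC(=O)N(C)OC)c(OCc2ccccc2)cc1OCc1ccccc1
F2 | step 9 | 2-{3-[2,4-bis(benzyloxy)-5-methoxyphenyl]prop-2-ynoyl}-5-methoxy-3-(methoxymethoxy)phenyl N-isopropylcarbamate | COCOc1cc(OC)cc(OC(=O)NC(C)C)c1C(=O)C#Cc1cc(OC)c(OCc2ccccc2)cc1OCc1ccccc1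
F3 | step 3 | 5-methoxy-1,3-phenylene bis(N-isopropylcarbamate) | COc1cc(OC(=O)NC(C)C)cc(OC(=O)NC(C)C)c1
F4 | step 3 | 5-methoxy-2-(trimethylsilyl)-1,3-phenylene bis(N-isopropylcarbamate) | COc1cc(OC(=O)NC(C)C)c([Si](C)(C)C)c(OC(=O)NC(C)C)c1
F5 | step 3 | 5-methoxy-2-(trimethylsilyl)benzene-1,3-diol | COc1cc(O)c([Si](C)(C)C)c(O)c1
F6 | step 13 | 3-(benzyloxy)-2-[2,4-bis(benzyloxy)-5-methoxyphenyl]-8-iodo-7-methoxy-5-(methoxymethoxy)-4H-chromen-4-one | COCOc1cc(OC)c(I)c2oc(-c3cc(OC)c(OCc4ccccc4)cc3OCc3ccccc3)c(OCc3ccccc3)c(=O)c12
F7 | step 13 | 3-(benzyloxy)-2-[2,4-bis(benzyloxy)-5-methoxyphenyl]-7,8-dimethoxy-5-(methoxymethoxy)-4H-chromen-4-one | COCOc1cc(OC)c(OC)c2oc(-c3cc(OC)c(OCc4ccccc4)cc3OCc3ccccc3)c(OCc3ccccc3)c(=O)c12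
F8 | step 10 | racemic cis-fused 2-[2,4-bis(benzyloxy)-5-methoxyphenyl]-2,3-epoxy-7-methoxy-5-(methoxymethoxy)chroman-4-one | COCOc1cc(OC)cc2OC3(c4cc(OC)c(OCc5ccccc5)cc4OCc4ccccc4)OC3C(=O)c12
F9 | step 10 | 2-[2,4-bis(benzyloxy)-5-methoxyphenyl]-3,5-dihydroxy-7-methoxy-4H-chromen-4-one | COc1cc(O)c2c(=O)c(O)c(-c3cc(OC)c(OCc4ccccc4)cc3OCc3ccccc3)oc2c1
F10 | step 8 | {[2,4-bis(benzyloxy)-5-methoxyphenyl]ethynyl}trimethylsilane | COc1cc(C#C[Si](C)(C)C)c(OCc2ccccc2)cc1OCc1ccccc1
F11 | step 8 | 1,5-bis(benzyloxy)-2-ethynyl-4-methoxybenzene | COc1cc(C#C)c(OCc2ccccc2)cc1OCc1ccccc1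
A1 | alternative 1 | 4'-benzyloxy-5,7,8,5'-tetramethoxyflavonol with O3 and O2' joined by a methylene bridge (seven-membered dioxepine) | COc1cc(OC)c2c(=O)c3OCOc4cc(OCc5ccccc5)c(OC)cc4-c3oc2c1OC
A2 | alternative 1 | 3-{[5-(benzyloxy)-2-bromo-4-methoxyphenoxy]methoxy}-5,7,8-trimethoxy-4H-chromen-4-one | COc1cc(OC)c2c(=O)c(OCOc3cc(OCc4ccccc4)c(OC)cc3Br)coc2c1OC
A3 | alternative 2 | 3-(benzyloxy)-2-[2,4-bis(benzyloxy)-5-methoxyphenyl]-5,7-dihydroxy-8-methoxy-4H-chromen-4-one | COc1c(O)cc(O)c2c(=O)c(OCc3ccccc3)c(-c3cc(OC)c(OCc4ccccc4)cc3OCc3ccccc3)oc12
A4 | alternative 2 | racemic tert-butyl 4-{5-(benzyloxy)-6-[2,4-bis(benzyloxy)-5-methoxyphenyl]-4-oxo-4H-pyran-2-yl}-4-methoxy-3-oxobutanoate | CC(C)(C)OC(=O)CC(=O)C(OC)c1cc(=O)c(OCc2ccccc2)c(-c2cc(OC)c(OCc3ccccc3)cc2OCc2ccccc2)o1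
A5 | alternative 2 | kojic acid, 5-hydroxy-2-(hydroxymethyl)-4H-pyran-4-one | OCc1cc(=O)c(O)co1
A6 | alternative 3 | 3-(benzyloxy)-2-[2-hydroxy-5-methoxy-4-(methoxymethoxy)phenyl]-5,7,8-trimethoxy-4H-chromen-4-one | COCOc1cc(O)c(-c2oc3c(OC)c(OC)cc(OC)c3c(=O)c2OCc2ccccc2)cc1OC
A7 | alternative 3 | 3-(benzyloxy)-2-ethynyl-5,7,8-trimethoxy-4H-chromen-4-one | C#Cc1oc2c(OC)c(OC)cc(OC)c2c(=O)c1OCc1ccccc1
A8 | alternative 3 | pentacarbonyl{methoxy[1-(methoxymethoxy)ethenyl]methylidene}chromium | COCOC(=C)C(OC)=[Cr](=C=O)(=C=O)(=C=O)(=C=O)=C=O
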